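## Numbering and conventions

The chain of the target is numbered C1–C19 from the methyl end of the pentyl group. C1–C5 are the pentyl group, the oxolane ring is O, C6, C7, C8, C9, the ester carbinol is C10 and the alkene is C18=C19. Carbohydrate positions are written "sugar C1 … sugar C6"; sugar C1–C6 become C10–C5 of the chain.

Compound numbers 1–21 are those of the steps and of the compound list. The main ones are: 1 diacetone-D-glucose, 3 its 3-deoxy derivative, 6 the 5,6-epoxide, 10 the 5-O-mesylate (precursor of the key step), 13 the oxolane dimethyl acetal (product of the key step), 15 the aldehyde, 18 the C10 alcohol, 20 the silylated ester and 21 the target.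

Assumption: n-butyllithium in hexanes is taken as the commercial butyl source (no butyl halide is needed); methanolic HCl and HF·pyridine are bought as such.

## Analysis of the target

- Target 21 is a C19 chain in which an oxygen bridges C6 and C9 to form an oxolane (O, C6, C7, C8, C9). C6 carries the pentyl group, C7 a free hydroxyl, C8 is a methylene, and C9 carries the C10 carbinol, which is esterified with dodecanoic acid and runs on to the terminal alkene C18=C19.
- There are four stereocentres: C6 (S), C7 (S), C9 (R) and C10 (R). On the ring the pentyl group and the C7 hydroxyl are cis, the C9 side chain is trans to both, and C9/C10 are threo.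
- The terminal alkene rules out hydrogenation, hydroboration, ozonolysis and metathesis catalysts once it is in place. The ester does not tolerate hydride, strong base or organometallic reagents.
- Two secondary oxygens, O7 and O10, must be told apart so that only O10 is acylated.
- The difficulty is stereochemical. C7 and C9 are separated by the C8 methylene, so one ring centre cannot simply relay to the next, and C10 has to be set beside the ring.
- The strategy rests on the oxygenation pattern of C10–C9–C8–C7–C6–C5. It is that of a 3-deoxyhexose: aldehyde level at C10 (sugar C1), oxygen on C9 (sugar C2), none on C8 (sugar C3), oxygen on C7 and C6 (sugar C4 and C5), and carbon at C5 (sugar C6).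
- With D-glucose, C9 and C7 have the correct absolute configuration as they stand. Only C6 is the mirror image of sugar C5, and the ring O–C6 bond is exactly the bond whose formation by displacement inverts that centre.

## Retrosynthetic reasoning

**21 ⇒ 20.** The O7–Si bond is cut last. The C7 hydroxyl travels as a silyl ether so that acylation of O10 meets a single free hydroxyl. The forward step has to cleave a hindered silyl ether without transesterifying the dodecanoate or touching C18=C19.

**20 ⇒ 18 + 19.** The acyl–O10 bond is cut. The long acyl chain then enters as acid chloride 19 after all organometallic chemistry is over. The forward step is a plain acylation of the only free hydroxyl of 18, with retention at C10.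

**18 ⇒ 15 + 17 (made from 16).** The C10–C11 bond is cut next to the ring. This puts C10 at the aldehyde oxidation level, which is what sugar C1 supplies, and brings the alkene in with a ready-made C9 nucleophile. The forward addition must set C10 as (R), threo to C9; the ring oxygen on C9 is the handle for chelation control.

**15 ⇒ 14 ⇒ 13.** The aldehyde is traced back to its dimethyl acetal and the silyl ether to the free C7 hydroxyl. No skeletal bond is cut. The aldehyde stays masked until it is needed, and the protecting group goes onto the only hydroxyl present.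

**13 ⇒ 10 (through 11 and 12).** The ring O–C6 bond is cut, leaving the oxygen on C9 and turning C6 into a sulfonate-bearing carbon of opposite configuration. Cutting the other ring bond, O–C9, would put the leaving group next to the acetal carbon, where displacement is slow, and would disturb a centre the sugar already supplies correctly. The chosen cut turns the ring into furanose acetonide 10 of the 3-deoxy-D-gluco series. The forward reaction must open the acetonide to the acyclic dimethyl acetal 12 and close the oxolane by SN2 displacement with inversion.

**10 ⇒ 9 ⇒ 6 + 7 (as cuprate 8).** After removal of the sulfonyl group, the C4–C5 bond (sugar C6–butyl) is cut. An epoxide between sugar C5 and C6 is the natural electrophile. It is opened at the primary carbon, so the carbinol centre at sugar C5 comes through unchanged with its oxygen free for sulfonylation.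

**6 ⇒ 4 (through 5) ⇒ 3.** The epoxide is traced to the 5,6-diol 4, and that to diacetonide 3 by selective unmasking of the terminal acetonide. The forward steps must distinguish the primary from the secondary hydroxyl and close the oxirane by attack of O5 on sugar C6, which leaves sugar C5 untouched.

**3 ⇒ 2 ⇒ 1.** The C8 methylene is traced to the sugar C3 hydroxyl, the only free hydroxyl of 1. Radical deoxygenation through xanthate 2 needs no protecting-group work and cannot epimerise the neighbouring centres.

## Alternatives that were turned down

**Alternative 1:** ring closure by metathesis at C8=C9.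

- Disconnection: the C8–C9 bond, drawn as the double bond of the 2,3-dihydrofuran (2S,3S)-5-[(1R)-1-(tert-butyldimethylsilyloxy)dec-9-en-1-yl]-3-(methoxymethoxy)-2-pentyl-2,3-dihydrofuran A1. The ring O–C9 bond is traced to the ester (3S,4S)-3-(methoxymethoxy)non-1-en-4-yl (2R)-2-(tert-butyldimethylsilyloxy)undec-10-enoate A3, which joins a C5–C8 half to a C9–C19 half.
- Forward key step: A3 is methylenated to the enol ether (3S,4S)-4-{[(3R)-3-(tert-butyldimethylsilyloxy)dodeca-1,11-dien-2-yl]oxy}-3-(methoxymethoxy)non-1-ene A2. The second-generation Grubbs catalyst, RuCl2(=CHPh)(H2IMes)(PCy3), then joins the C8 vinyl carbon to the enol ether carbon C9 to give A1.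
- For it: the route is convergent, so its longest linear sequence would be shorter than the one chosen here. C10 comes from an enantiopure α-oxygenated acid, so no diastereoselective addition is needed at that centre. On both points it is stronger.
- Against it: A2 already carries the C18=C19 terminal alkene, the olefin most reactive towards the ruthenium carbene, so oligomerisation and cross-metathesis compete with closure onto the reluctant 1,1-disubstituted enol ether. Masking the alkene would cost extra steps.
- Against it: the key step leaves C9 sp2. It must then be reduced with the correct facial sense while C18=C19 survives, which excludes catalytic hydrogenation and leaves an ionic reduction whose selectivity would rest on the C7 oxygen alone.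
- Against it: two orthogonal protecting groups must be removed in order, and both halves need their own asymmetric syntheses.
- Comparison: the chosen route is linear, but it takes all three ring centres from the sugar or from a stereospecific inversion, and the alkene never meets a metathesis or hydrogenation catalyst.

**Alternative 2:** Paternò–Büchi addition across C6=C7.

- Disconnection: the C5–C6 and O–C7 bonds. The pentyl carbons and the C7 oxygen are added across the enol ether of (1R)-1-[(2R)-2,3-dihydrofuran-2-yl]dec-9-en-1-yl dodecanoate A5, which already holds the ester.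
- Forward key step: irradiation of pentanal A6 with A5 should give the cis-fused oxetane (1R)-1-(7-butyl-2,6-dioxabicyclo[3.2.0]heptan-3-yl)dec-9-en-1-yl dodecanoate A4.
- For it: it is the shortest plan on paper, needs no protecting groups, and fixes the cis relation of the C6 carbon substituent and the C7 oxygen in one step through the cis ring fusion. The regiochemistry (carbonyl oxygen to the β-carbon C7) matches the usual preference of enol ethers. In step and atom economy it is clearly stronger.
- Against it: the route then depends on reductive cleavage of the unactivated C5–O bond of the oxetane while the C7–O bond stays. No dependable method exists for a non-benzylic oxetane, and hydrogenolysis would also saturate C18=C19.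
- Against it: an aliphatic aldehyde such as A6 loses much of its excited state to α-cleavage and γ-hydrogen abstraction, and reacts through both singlet and triplet states, which erodes selectivity.
- Against it: facial control would come only from the C9 substituent across the ring oxygen, the C18=C19 alkene is itself a partner for the excited carbonyl, and A5 still needs an enantioselective synthesis of C9 and C10.
- Comparison: the chosen route is longer, but every step belongs to an established reaction class and no stereocentre depends on a photochemical facial preference.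

**Alternative 3:** oxidative ring contraction of a dihydropyran.

- Disconnection: the ring O–C9 bond, made with extrusion of C10 from the six-membered enol ether (2S,3S)-3-(tert-butyldimethylsilyloxy)-2-pentyl-3,4-dihydro-2H-pyran A8, in which the ring oxygen sits on C10.
- Forward key step: Tl(NO3)3 (trivalent thallium) or PhI(OH)OTs (trivalent iodine) in methanol adds to C9 while methanol adds to C10. A 1,2-shift of the ring oxygen from C10 to C9 then expels the electrophile and releases C10 as a dimethyl acetal, giving (2S,3S,5R)-3-(tert-butyldimethylsilyloxy)-5-(dimethoxymethyl)-2-pentyloxolane A7.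
- For it: A7 is the O7-protected analogue of 14, so this plan joins the same endgame and saves the silylation step. The ring-forming step needs no unfavourable equilibrium to an acyclic form. On both points it is as strong as or stronger than the chosen route.
- Against it: the C9 configuration is decided by the face at which the electrophile adds to C9=C10. In A8 the allylic carbon C8 is unsubstituted and the nearest stereocentre, C7, is homoallylic, so nothing in the substrate secures the 2,5-trans arrangement.
- Against it: the thallium reagent is highly toxic, and the iodine variant can divert to other oxidation pathways.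
- Against it: A8 needs a de novo asymmetric synthesis of a cis-2,3-disubstituted dihydropyran, which would take about as many steps as steps 1–6 here.
- Comparison: the chosen route inherits C9 from the sugar and sets C6 by a stereospecific inversion, so it gives up the saved step in exchange for certainty at the ring centres.

Key step: step 7

## Steps

Step 1
Reactants: 1 1,2:5,6-di-O-isopropylidene-α-D-glucofuranose
Product: 2 1,2:5,6-di-O-isopropylidene-3-O-[(methylsulfanyl)carbonothioyl]-α-D-glucofuranose
Conditions: NaH, imidazole (cat.), THF, 0 °C; CS2; MeI, rt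
Reagents that add atoms: carbon disulfide, S=C=S; iodomethane, CI
Why: Xanthate formation on the only free hydroxyl (sugar C3): the alkoxide adds to CS2 and the dithiocarbonate salt is S-methylated; no stereocentre is touched.

Step 2
Reactants: 2 1,2:5,6-di-O-isopropylidene-3-O-[(methylsulfanyl)carbonothioyl]-α-D-glucofuranose
Product: 3 3-deoxy-1,2:5,6-di-O-isopropylidene-α-D-ribo-hexofuranose
Conditions: Bu3SnH, azobisisobutyronitrile (AIBN, cat.), toluene, reflux
Reagents that add atoms: none
Why: Barton–McCombie deoxygenation: the stannyl radical adds to C=S, β-scission gives the secondary radical at sugar C3, which abstracts hydrogen from Bu3SnH; the carbon becomes the C8 methylene and both acetonides are inert to radicals.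

Step 3
Reactants: 3 3-deoxy-1,2:5,6-di-O-isopropylidene-α-D-ribo-hexofuranose
Product: 4 3-deoxy-1,2-O-isopropylidene-α-D-ribo-hexofuranose
Conditions: AcOH/H2O (3:1), rt
Reagents that add atoms: none
Why: Selective acetal hydrolysis: the terminal 5,6-dioxolane should be cleaved well before the 1,2-acetonide, which is cis-fused to the furanose and adjacent to the anomeric centre; the reaction is stopped at the diol.

Step 4
Reactants: 4 3-deoxy-1,2-O-isopropylidene-α-D-ribo-hexofuranose
Product: 6 5,6-anhydro-3-deoxy-1,2-O-isopropylidene-α-D-ribo-hexofuranose, via 6-O-tosyl diol 5 (not isolated)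
Conditions: TsCl (1.05 equiv), pyridine, CH2Cl2, 0 °C; then MeOH, K2CO3, rt
Reagents that add atoms: none
Why: Regioselective sulfonylation of the primary O6 followed by intramolecular Williamson closure (3-exo-tet) by O5; the C5–O5 bond is never broken, so sugar C5 keeps its D (R) configuration.

Step 5
Reactants: 6 5,6-anhydro-3-deoxy-1,2-O-isopropylidene-α-D-ribo-hexofuranose; 7 n-butyllithium
Product: 9 6-C-butyl-3,6-dideoxy-1,2-O-isopropylidene-α-D-ribo-hexofuranose, via lithium dibutylcuprate 8 (not isolated)
Conditions: CuI, 7 (2 equiv per Cu), Et2O, −40 °C; then 6, −40 → 0 °C; aq. NH4Cl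
Reagents that add atoms: none
Why: SN2 opening of a terminal epoxide by a Gilman cuprate at the unhindered primary carbon (sugar C6) forms the C4–C5 bond of the chain; the carbinol centre at sugar C5 is not involved and stays (R).

Step 6
Reactants: 9 6-C-butyl-3,6-dideoxy-1,2-O-isopropylidene-α-D-ribo-hexofuranose
Product: 10 6-C-butyl-3,6-dideoxy-1,2-O-isopropylidene-5-O-methanesulfonyl-α-D-ribo-hexofuranose
Conditions: MsCl, Et3N, CH2Cl2, 0 °C
Reagents that add atoms: methanesulfonyl chloride, CS(Cl)(=O)=O
Why: Sulfonylation of the only hydroxyl; only the O–S bond forms, so the configuration at sugar C5 is retained and the leaving group for the ring closure is in place.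

Step 7
Reactants: 10 6-C-butyl-3,6-dideoxy-1,2-O-isopropylidene-5-O-methanesulfonyl-α-D-ribo-hexofuranose
Product: 13 (2S,3S,5R)-5-(dimethoxymethyl)-2-pentyloxolan-3-ol, via methyl furanoside mesylate 11 (not isolated), via open-chain dimethyl acetal mesylate 12 (not isolated)
Conditions: HCl (ca. 0.5 M) in MeOH, reflux; then NaHCO3
Reagents that add atoms: methanol, CO
Why: Acid-catalysed transacetalisation exchanges the 1,2-acetonide for the methyl furanosides 11, which equilibrate with a small share of the open-chain dimethyl acetal 12. In 11 the O2 hydroxyl and the sugar C5 side chain lie on opposite faces of the furanose, so closure is possible only from 12, where O2–H attacks sugar C5 from the back of the C–OMs bond and forms the ring O–C6 bond. The closure is a 5-exo-tet Williamson-type etherification by a neutral hydroxyl, the reaction type known for 5-O-sulfonyl hexofuranose acetonides, which give 2,5-anhydroaldose dimethyl acetals in acidic methanol. The one new stereocentre, C6, is controlled only by the SN2 geometry: the (R) sulfonate carbon is inverted to (S), while C9 and C7 (sugar C2 and C4) take no part and keep their configuration. The displacement is irreversible and releases methanesulfonic acid, so it drains the furanoside/acetal equilibrium. The step needs chemoselectivity among three oxygen nucleophiles: O2 closes the favoured five-membered ring, O4 could only form an oxirane, which a neutral hydroxyl does not close in acid, and an acetal oxygen would have to form a six-membered oxonium ion; the absent sugar C3 hydroxyl removes any further anhydro ring. The freed O4 becomes the C7 hydroxyl, cis to the pentyl group and trans to the acetal carbon, so no internal acetal can form and the product should remain the dimethyl acetal.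

Step 8
Reactants: 13 (2S,3S,5R)-5-(dimethoxymethyl)-2-pentyloxolan-3-ol
Product: 14 tert-butyl{[(2S,3S,5R)-5-(dimethoxymethyl)-2-pentyloxolan-3-yl]oxy}diphenylsilane
Conditions: TBDPSCl, imidazole, 4-(dimethylamino)pyridine (DMAP, cat.), DMF, rt → 40 °C
Reagents that add atoms: tert-butyl(chloro)diphenylsilane, CC(C)(C)[Si](Cl)(c1ccccc1)c1ccccc1
Why: Silylation of the only hydroxyl; the tert-butyldiphenylsilyl ether is chosen because it should survive the aqueous acid of step 9 and the Grignard reagent of step 10 and can be removed by fluoride beside an ester.

Step 9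
Reactants: 14 tert-butyl{[(2S,3S,5R)-5-(dimethoxymethyl)-2-pentyloxolan-3-yl]oxy}diphenylsilane
Product: 15 (2R,4S,5S)-4-[(tert-butyldiphenylsilyl)oxy]-5-pentyloxolane-2-carbaldehyde
Conditions: TFA/H2O (1:1), CHCl3, 0 °C → rt; crude aldehyde dried azeotropically (toluene)
Reagents that add atoms: water, O
Why: Acetal hydrolysis; the α ring oxygen slows ionisation, so a strong acid is used, which the silyl ether should tolerate, and acidic conditions do not enolise the aldehyde, so C9 is not epimerised.

Step 10
Reactants: 15 (2R,4S,5S)-4-[(tert-butyldiphenylsilyl)oxy]-5-pentyloxolane-2-carbaldehyde; 16 9-bromonon-1-ene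
Product: 18 (1R)-1-[(2R,4S,5S)-4-[(tert-butyldiphenylsilyl)oxy]-5-pentyloxolan-2-yl]dec-9-en-1-ol, via non-8-en-1-ylmagnesium bromide 17 (not isolated)
Conditions: 16, Mg, Et2O, reflux; 15, MgBr2·OEt2, CH2Cl2, −78 °C, then the solution of 17, −78 → −40 °C; aq. NH4Cl
Reagents that add atoms: none
Why: Chelation-controlled (Cram chelate) Grignard addition: magnesium bridges the ring oxygen and the carbonyl oxygen and holds them syn-periplanar, so the nucleophile enters from the face flanked by H–C9 and not by the C8 methylene, which should give the (10R), threo alcohol; the silyl ether on C7 is trans to the aldehyde and does not interfere.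

Step 11
Reactants: 18 (1R)-1-[(2R,4S,5S)-4-[(tert-butyldiphenylsilyl)oxy]-5-pentyloxolan-2-yl]dec-9-en-1-ol; 19 dodecanoyl chloride
Product: 20 (1R)-1-[(2R,4S,5S)-4-[(tert-butyldiphenylsilyl)oxy]-5-pentyloxolan-2-yl]dec-9-en-1-yl dodecanoate
Conditions: 19, pyridine, 4-(dimethylamino)pyridine (DMAP, cat.), CH2Cl2, 0 °C → rt
Reagents that add atoms: none
Why: Nucleophilic acyl substitution with acylpyridinium catalysis on the only free hydroxyl; the O–acyl bond is formed, so C10 keeps its (R) configuration.

Step 12
Reactants: 20 (1R)-1-[(2R,4S,5S)-4-[(tert-butyldiphenylsilyl)oxy]-5-pentyloxolan-2-yl]dec-9-en-1-yl dodecanoate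
Product: 21 (1R)-1-[(2R,4S,5S)-4-hydroxy-5-pentyloxolan-2-yl]dec-9-en-1-yl dodecanoate
Conditions: HF·pyridine, pyridine, THF, 0 °C → rt
Reagents that add atoms: none
Why: Fluoride-driven Si–O cleavage in a buffered, weakly acidic medium, which should leave the ester and the alkene alone; acyl migration is not expected because O7 is trans to the C9 side chain and 1,4-related to O10.

## Compound list

1 | 1,2:5,6-di-O-isopropylidene-α-D-glucofuranose | CC1(C)OC[C@@H](O1)[C@@H]1[C@H](O)[C@H]2OC(C)(C)O[C@H]2O1 | starting material
2 | 1,2:5,6-di-O-isopropylidene-3-O-[(methylsulfanyl)carbonothioyl]-α-D-glucofuranose | CC1(C)OC[C@@H](O1)[C@@H]1[C@H](OC(=S)SC)[C@H]2OC(C)(C)O[C@H]2O1 | intermediate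
3 | 3-deoxy-1,2:5,6-di-O-isopropylidene-α-D-ribo-hexofuranose | CC1(C)OC[C@@H](O1)[C@@H]1C[C@H]2OC(C)(C)O[C@H]2O1 | intermediate
4 | 3-deoxy-1,2-O-isopropylidene-α-D-ribo-hexofuranose | OC[C@@H](O)[C@@H]1C[C@H]2OC(C)(C)O[C@H]2O1 | intermediate
5 | 3-deoxy-1,2-O-isopropylidene-6-O-(4-methylbenzenesulfonyl)-α-D-ribo-hexofuranose | Cc1ccc(cc1)S(=O)(=O)OC[C@@H](O)[C@@H]1C[C@H]2OC(C)(C)O[C@H]2O1 | intermediate (not isolated)
6 | 5,6-anhydro-3-deoxy-1,2-O-isopropylidene-α-D-ribo-hexofuranose | O1C[C@@H]1[C@@H]2C[C@H]3OC(C)(C)O[C@H]3O2 | intermediate
7 | n-butyllithium | [Li]CCCC | starting material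
8 | lithium dibutylcuprate | [Li+].CCCC[Cu-]CCCC | intermediate (not isolated)
9 | 6-C-butyl-3,6-dideoxy-1,2-O-isopropylidene-α-D-ribo-hexofuranose | CCCCC[C@@H](O)[C@@H]1C[C@H]2OC(C)(C)O[C@H]2O1 | intermediate
10 | 6-C-butyl-3,6-dideoxy-1,2-O-isopropylidene-5-O-methanesulfonyl-α-D-ribo-hexofuranose | CCCCC[C@@H](OS(C)(=O)=O)[C@@H]1C[C@H]2OC(C)(C)O[C@H]2O1 | intermediate
11 | methyl 6-C-butyl-3,6-dideoxy-5-O-methanesulfonyl-D-ribo-hexofuranoside (both anomers) | CCCCC[C@@H](OS(C)(=O)=O)[C@@H]1C[C@@H](O)C(OC)O1 | intermediate (not isolated)
12 | 6-C-butyl-3,6-dideoxy-5-O-methanesulfonyl-D-ribo-hexose dimethyl acetal | CCCCC[C@@H](OS(C)(=O)=O)[C@@H](O)C[C@@H](O)C(OC)OC | intermediate (not isolated)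
13 | (2S,3S,5R)-5-(dimethoxymethyl)-2-pentyloxolan-3-ol | COC(OC)[C@H]1C[C@H](O)[C@H](CCCCC)O1 | intermediate
14 | tert-butyl{[(2S,3S,5R)-5-(dimethoxymethyl)-2-pentyloxolan-3-yl]oxy}diphenylsilane | COC(OC)[C@H]1C[C@H](O[Si](c2ccccc2)(c2ccccc2)C(C)(C)C)[C@H](CCCCC)O1 | intermediate
15 | (2R,4S,5S)-4-[(tert-butyldiphenylsilyl)oxy]-5-pentyloxolane-2-carbaldehyde | O=C[C@H]1C[C@H](O[Si](c2ccccc2)(c2ccccc2)C(C)(C)C)[C@H](CCCCC)O1 | intermediate
16 | 9-bromonon-1-ene | C=CCCCCCCCBr | starting material
17 | non-8-en-1-ylmagnesium bromide | C=CCCCCCCC[Mg]Br | intermediate (not isolated)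
18 | (1R)-1-[(2R,4S,5S)-4-[(tert-butyldiphenylsilyl)oxy]-5-pentyloxolan-2-yl]dec-9-en-1-ol | C=CCCCCCCC[C@@H](O)[C@H]1C[C@H](O[Si](c2ccccc2)(c2ccccc2)C(C)(C)C)[C@H](CCCCC)O1 | intermediate
19 | dodecanoyl chloride | CCCCCCCCCCCC(Cl)=O | starting material
20 | (1R)-1-[(2R,4S,5S)-4-[(tert-butyldiphenylsilyl)oxy]-5-pentyloxolan-2-yl]dec-9-en-1-yl dodecanoate | C=CCCCCCCC[C@@H](OC(=O)CCCCCCCCCCC)[C@H]1C[C@H](O[Si](c2ccccc2)(c2ccccc2)C(C)(C)C)[C@H](CCCCC)O1 | intermediate
21 | (1R)-1-[(2R,4S,5S)-4-hydroxy-5-pentyloxolan-2-yl]dec-9-en-1-yl dodecanoate | C=CCCCCCCC[C@@H](OC(=O)CCCCCCCCCCC)[C@H]1C[C@H](O)[C@H](CCCCC)O1 | target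

## Step count and least certain steps

Total: 12 steps. Longest linear sequence: 12 steps (1 → 21); 7, 16 and 19 are bought and enter in steps 5, 10 and 11.

**Step 7 (key step).**
- What may go wrong: the open-chain acetal 12 is only a small equilibrium share, so the reaction may stall at the furanosides 11. Prolonged heating in acid then invites solvolysis of the secondary sulfonate by the solvent, ionisation with loss of stereospecificity at sugar C5, or elimination.
- Fallback: setting out from 10, the furanose would be opened irreversibly instead of through a minor equilibrium. Ethanethiol and concentrated HCl at 0 °C should convert the acetonide into the acyclic thioacetal 6-C-butyl-3,6-dideoxy-5-O-methanesulfonyl-D-ribo-hexose diethyl dithioacetal F1. Warming this with NaHCO3 in DMF should close the ring by the same 5-exo-tet attack of O2 on sugar C5 with inversion, giving (2S,3S,5R)-5-[bis(ethylsulfanyl)methyl]-2-pentyloxolan-3-ol F2. Oxidative exchange of the thioacetal with PhI(OCOCF3)2 in methanol comes back to the route at 13.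

**Step 10.**
- What may go wrong: poor facial selectivity, if the Grignard reagent adds to aldehyde that is not chelated (ether competing for magnesium), so that a Felkin–Anh pathway delivers the C10 epimer; enolisation of the aldehyde with epimerisation at C9 is a second loss.
- Fallback: setting out from the mixture of 18 and its epimer (1S)-1-[(2R,4S,5S)-4-[(tert-butyldiphenylsilyl)oxy]-5-pentyloxolan-2-yl]dec-9-en-1-ol F3, oxidation with Dess–Martin periodinane would give the ketone 1-[(2R,4S,5S)-4-[(tert-butyldiphenylsilyl)oxy]-5-pentyloxolan-2-yl]dec-9-en-1-one F4. Reduction with LiBH(s-Bu)3 in THF at −78 °C should then come back to the route at 18. With this bulky, non-chelating hydride the ring C–O bond stands anti to the incoming hydride (Felkin–Anh), which leads to the threo alcohol. A chelating hydride such as Zn(BH4)2 would give the wrong epimer and is avoided.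

**Step 9.**
- What may go wrong: hydrolysis of an acetal whose oxocarbenium ion is destabilised by the α ring oxygen is slow. Forcing it risks loss of the silyl ether and handling losses through hydration of the aldehyde.
- Fallback: setting out from 13, the order of the two steps would be reversed. Aqueous TFA on the unprotected acetal should give (2R,4S,5S)-4-hydroxy-5-pentyloxolane-2-carbaldehyde F5, which cannot form an internal hemiacetal because the hydroxyl is trans to the formyl group. Silylation with TBDPSCl and imidazole then comes back to the route at 15, so the silyl ether never meets the acid.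

**Step 5.**
- What may go wrong: thermal decomposition of the cuprate before the epoxide is consumed, or opening of the epoxide by iodide to an iodohydrin.
- Fallback: setting out from 6, the carbon nucleophile would be changed to an alkyne. But-1-ynyllithium (from but-1-yne and 7) with BF3·OEt2 in THF at −78 °C should open the epoxide at sugar C6 to give 6-C-(but-1-yn-1-yl)-3,6-dideoxy-1,2-O-isopropylidene-α-D-ribo-hexofuranose F6. Hydrogenation over Pd/C (palladium on carbon), harmless at this stage because no alkene is yet present, comes back to the route at 9.

## Further compounds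

F1 | step 7 | 6-C-butyl-3,6-dideoxy-5-O-methanesulfonyl-D-ribo-hexose diethyl dithioacetal | CCCCC[C@@H](OS(C)(=O)=O)[C@@H](O)C[C@@H](O)C(SCC)SCC
F2 | step 7 | (2S,3S,5R)-5-[bis(ethylsulfanyl)methyl]-2-pentyloxolan-3-ol | CCSC(SCC)[C@H]1C[C@H](O)[C@H](CCCCC)O1
F3 | step 10 | (1S)-1-[(2R,4S,5S)-4-[(tert-butyldiphenylsilyl)oxy]-5-pentyloxolan-2-yl]dec-9-en-1-ol | C=CCCCCCCC[C@H](O)[C@H]1C[C@H](O[Si](c2ccccc2)(c2ccccc2)C(C)(C)C)[C@H](CCCCC)O1
F4 | step 10 | 1-[(2R,4S,5S)-4-[(tert-butyldiphenylsilyl)oxy]-5-pentyloxolan-2-yl]dec-9-en-1-one | C=CCCCCCCCC(=O)[C@H]1C[C@H](O[Si](c2ccccc2)(c2ccccc2)C(C)(C)C)[C@H](CCCCC)O1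
F5 | step 9 | (2R,4S,5S)-4-hydroxy-5-pentyloxolane-2-carbaldehyde | O=C[C@H]1C[C@H](O)[C@H](CCCCC)O1
F6 | step 5 | 6-C-(but-1-yn-1-yl)-3,6-dideoxy-1,2-O-isopropylidene-α-D-ribo-hexofuranose | CCC#CC[C@@H](O)[C@@H]1C[C@H]2OC(C)(C)O[C@H]2O1
A1 | alternative 1 | (2S,3S)-5-[(1R)-1-(tert-butyldimethylsilyloxy)dec-9-en-1-yl]-3-(methoxymethoxy)-2-pentyl-2,3-dihydrofuran | C=CCCCCCCC[C@@H](O[Si](C)(C)C(C)(C)C)C1=C[C@H](OCOC)[C@H](CCCCC)O1
A2 | alternative 1 | (3S,4S)-4-{[(3R)-3-(tert-butyldimethylsilyloxy)dodeca-1,11-dien-2-yl]oxy}-3-(methoxymethoxy)non-1-ene | C=CCCCCCCC[C@@H](O[Si](C)(C)C(C)(C)C)C(=C)O[C@@H](CCCCC)[C@@H](OCOC)C=C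
A3 | alternative 1 | (3S,4S)-3-(methoxymethoxy)non-1-en-4-yl (2R)-2-(tert-butyldimethylsilyloxy)undec-10-enoate | C=CCCCCCCC[C@@H](O[Si](C)(C)C(C)(C)C)C(=O)O[C@@H](CCCCC)[C@@H](OCOC)C=C
A4 | alternative 2 | (1R)-1-(7-butyl-2,6-dioxabicyclo[3.2.0]heptan-3-yl)dec-9-en-1-yl dodecanoate (cis-fused, oxetane anti to the side chain, butyl exo) | C=CCCCCCCC[C@@H](OC(=O)CCCCCCCCCCC)[C@H]1C[C@@H]2O[C@@H](CCCC)[C@@H]2O1
A5 | alternative 2 | (1R)-1-[(2R)-2,3-dihydrofuran-2-yl]dec-9-en-1-yl dodecanoate | C=CCCCCCCC[C@@H](OC(=O)CCCCCCCCCCC)[C@H]1CC=CO1
A6 | alternative 2 | pentanal | CCCCC=O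
A7 | alternative 3 | (2S,3S,5R)-3-(tert-butyldimethylsilyloxy)-5-(dimethoxymethyl)-2-pentyloxolane | COC(OC)[C@H]1C[C@H](O[Si](C)(C)C(C)(C)C)[C@H](CCCCC)O1
A8 | alternative 3 | (2S,3S)-3-(tert-butyldimethylsilyloxy)-2-pentyl-3,4-dihydro-2H-pyran | C1=CO[C@@H](CCCCC)[C@@H](O[Si](C)(C)C(C)(C)C)C1
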